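The readings are calculated for an exercise.

The vessel was stirred and isothermal, and Z was fed over 2.5 s onto 2.5 µM of X. The beta run is this same flask followed early, and I wanted its state at 15 min.

- beta: Z 5 mM (fed, over 2.5 s); X 2.5 µM; the very flask that is asked about, followed so far
- flask: Z 5.0 mM (fed, over 2.5 s); X 2.5 µM; time 15 min

- beta (time / min: Z / %, J / %, E / %): 0.417: 33.1, 45.8, 22.4; 1.33: 4.7, 46.5, 48.6; 2.00: 3.3, 44.7, 51.6; 3.00: 1.2, 46.0, 51.2; 5.00: 1.3, 46.4, 53.0; 6.00: 1.1, 47.4, 54.1

(readings scatter by 1 percentage point)

- the reaction counts as stopped when no species that holds the Z changes by six tenths of a point or more over the second half of the time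

- why nothing more happens at 15 min, or that something still does (all of Z has reacted / no working catalyst is left / it is still moving / forward and back rates have come level)
- conversion of Z at 15 min
- amount of J at 15 min, in percent of the Z charged
- amount of E at 15 min, in percent of the Z charged

I followed one molecule of Z to where it finished and carried one quantity, the J share: J divided by J plus E, summed over the last 3 beta readings, which came to 46.9 %. My first objection was that a fork with a fixed chance keeps a constant share, yet the beta share read 67.2 % at 0.417 min and 48.9 % at 1.33 min before it levelled. So I took the late share, tentatively, as a balance between J and E, which is thermodynamic rather than kinetic control.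

My second objection was that [Z] still read 1.20 % on average over those readings. Counting that residue as E moved the share to 46.3 %, which was a small change. The residue itself was also doubtful, since its mean carried a standard error of 0.58 percentage points, and J plus E fell short of the charge by 0.63 points on average over the same readings. I therefore committed to Z being used up, with conversion near 100 %, J at 46.9 % and E at 53.1 %, though these readings could not exclude a dying catalyst.

The forecast gave forward and back rates have come level, with conversion 98.8 %, J 46.2 % and E 52.7 %, and it argued that “A dying catalyst would need fine-tuning to stop Z there”. I parted from it on the ending.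

The flask at 15 min gave all of Z has reacted, with conversion >99.9 %, J 46.6 % and E 52.7 %, while X stood at 3.19 % of its charge and Q at 96.8 %.

    G → X + J (k = 183 /s)
    2 X → Q (k = 6960 /M/s)
    Z → D (k = 2.84 × 10⁻⁴ /s)
    Z + X ⇌ G (K = 277 /M, k = 99300 /M/s)
    J + X ⇌ E + X, rate k5*[X]*[J] forward; the back reaction follows from the equilibrium constant (K = 1.13, k = 29900 /M/s)

D held 0.679 % of the charge in this flask, and the J share applied to what remained gives 46.6 % of J. For the same flask read at 40 min, the same reckoning gives 46.6 % of J and 52.7 % of E. That flask gave J 46.6 % and E 52.7 %, with X at 1.20 % of its charge.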